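The route rests on tracing the C4–O bond of the tertiary carbinol back to a ketone: C4, C1', C2', C3' and C4' are tied into a temporary cyclopentanone in which carbonyl carbon C4' occupies the place of the hydroxyl oxygen. A single Baeyer–Villiger oxidation then makes the C4–O bond with retention, enlarges the carbocycle to a six-membered lactone and turns C4' into the handle for the E side chain. Its precursor is a pulegone-derived 2,2,3-trisubstituted cyclopentanone with the C3 butynyl arm trans to the C1' methyl group and a silyloxymethyl group as C5. B-alkyl Suzuki coupling, ring-closing alkyne metathesis and hydroxyl-directed methylmagnesiation finally build the fourteen-membered ring C1–C14.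

Key step: step 7

Numbering: ring C1(CH3)=C2, C3, C4 (carbinol), C5 to C14 (methyl groups on C7 and C11); side chain on C4: C1'(CH3)–C2'–C3'–C4'=C5'(CH3)–C6'H2OH.

Remark on the chemistry: stereocentres that are erased later (C2 of 2, C1 of 3 and 4, the carbinol carbon of 7 and 8, the anomeric carbon of 14) are carried as epimer mixtures and are left open in the SMILES.

**Route**

Step 1
Reactants: 1 (R)-pulegone
Product: 3 methyl (2R)-2-methyl-5-(propan-2-ylidene)cyclopentane-1-carboxylate (methyl pulegenate), via pulegone dibromide 2 (not isolated)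
Conditions: Br2, NaHCO3, Et2O, −10 °C; then NaOMe, MeOH, reflux
Reagents that add atoms: sodium methoxide, C[O-].[Na+]
Why: Bromine adds across the tetrasubstituted alkene and methoxide then drives a Favorskii rearrangement (cyclopropanone, ring opening, loss of the second bromide), the classical ring contraction of pulegone, which does not touch the methyl-bearing stereocentre and forms the ester-bearing carbon as an inconsequential epimer mixture.

Step 2
Reactants: 3 methyl pulegenate
Product: 4 methyl (2R)-2-methyl-5-oxocyclopentane-1-carboxylate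
Conditions: O3, CH2Cl2/MeOH, −78 °C; then Me2S
Reagents that add atoms: ozone, [O-][O+]=O
Why: Ozonolysis with reductive work-up cleaves the isopropylidene group to the ring ketone and gives the β-keto ester, whose C1 equilibrates through the enol.

Step 3
Reactants: 4 methyl (2R)-2-methyl-5-oxocyclopentane-1-carboxylate; 5 1-bromobut-2-yne
Product: 6 methyl (1R,2R)-1-(but-2-yn-1-yl)-2-methyl-5-oxocyclopentane-1-carboxylate
Conditions: K2CO3, acetone, reflux
Reagents that add atoms: none
Why: C-alkylation of the β-keto ester enolate (SN2 at the propargylic bromide) should occur on the ring face opposite the neighbouring C2 methyl group, so the quaternary centre is set under substrate control with butynyl trans to methyl.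

Step 4
Reactants: 6 alkylated keto ester
Product: 7 (2S,3R)-2-(but-2-yn-1-yl)-2-(hydroxymethyl)-3-methylcyclopentan-1-ol
Conditions: LiAlH4, THF, 0 °C → rt
Reagents that add atoms: none
Why: Hydride reduction takes ketone and ester to the diol while the isolated internal alkyne is inert; the new carbinol centre forms as a mixture that step 6 removes.

Step 5
Reactants: 7 diol
Product: 8 (2S,3R)-2-(but-2-yn-1-yl)-2-{[tert-butyl(dimethyl)silyl]oxymethyl}-3-methylcyclopentan-1-ol
Conditions: TBSCl, imidazole, DMF, 0 °C
Reagents that add atoms: tert-butyldimethylsilyl chloride, CC(C)(C)[Si](C)(C)Cl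
Why: Silylation with a bulky chlorosilane should pick the primary hydroxyl over the hindered secondary ring hydroxyl (selective monosilylation of a diol).

Step 6
Reactants: 8 monosilyl ether
Product: 9 (2S,3R)-2-(but-2-yn-1-yl)-2-{[tert-butyl(dimethyl)silyl]oxymethyl}-3-methylcyclopentan-1-one
Conditions: Dess–Martin periodinane, CH2Cl2, rt
Reagents that add atoms: none
Why: Dess–Martin oxidation restores the ketone from both carbinol epimers without affecting the silyl ether or the alkyne.

Step 7
Reactants: 9 silyloxymethyl cyclopentanone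
Product: 10 (5R,6S)-6-(but-2-yn-1-yl)-6-{[tert-butyl(dimethyl)silyl]oxymethyl}-5-methyloxan-2-one
Conditions: mCPBA, NaHCO3, CH2Cl2, 0 °C → rt
Reagents that add atoms: 3-chloroperoxybenzoic acid, OOC(=O)c1cccc(Cl)c1
Why: The peracid adds to the ketone to give a Criegee adduct, and the fully substituted C4 shifts from C4' to the peroxide oxygen as the carboxylate leaves, which is the classical Baeyer–Villiger oxidation of an α-quaternary cyclopentanone. The six-membered lactone ring (O, C4, C1', C2', C3', C4') arises by one-atom ring expansion of the carbocycle through this 1,2-shift and not by a cyclisation. The migrating carbon keeps its configuration, so the new C4–O stereocentre is controlled by the quaternary centre set in step 3 and keeps its relation to the pulegone-derived C1' methyl group. The step needs migration of C4 in preference to the ring CH2 (C3'), which the higher migratory aptitude of a tertiary over a primary alkyl carbon secures. It also needs chemoselectivity, which the substrate provides because it holds no alkene and its internal alkyne and silyl ether are inert to buffered mCPBA.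

Step 8
Reactants: 10 silyloxymethyl lactone
Product: 11 (5R,6S)-6-(but-2-yn-1-yl)-6-(hydroxymethyl)-5-methyloxan-2-one
Conditions: HF·pyridine, THF/pyridine, 0 °C → rt
Reagents that add atoms: none
Why: Fluoride-driven desilylation under mildly acidic conditions frees the primary alcohol while the lactone, which serves as the protecting group of the C4 oxygen, should stay closed.

Step 9
Reactants: 11 hydroxymethyl lactone
Product: 12 (2S,3R)-2-(but-2-yn-1-yl)-3-methyl-6-oxooxane-2-carbaldehyde
Conditions: Dess–Martin periodinane, CH2Cl2, rt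
Reagents that add atoms: none
Why: Dess–Martin oxidation of the neopentyl primary alcohol gives an aldehyde that has no α-hydrogen and therefore cannot enolise or epimerise.

Step 10
Reactants: 12 lactone aldehyde
Product: 13 (5R,6R)-6-(but-2-yn-1-yl)-6-ethenyl-5-methyloxan-2-one
Conditions: Ph3PCH3Br, KN(SiMe3)2, THF, −78 → 0 °C
Reagents that add atoms: methyltriphenylphosphonium bromide, C[P+](c1ccccc1)(c1ccccc1)c1ccccc1.[Br-]
Why: Wittig methylenation with the non-stabilised ylide is much faster at the aldehyde than at the lactone carbonyl at low temperature and introduces C6.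

Step 11
Reactants: 13 vinyl lactone
Product: 14 (5R,6R)-6-(but-2-yn-1-yl)-6-ethenyl-5-methyloxan-2-ol
Conditions: i-Bu2AlH, CH2Cl2, −78 °C
Reagents that add atoms: none
Why: One equivalent of the aluminium hydride at low temperature stops at the lactol because the tetrahedral aluminate is stable until work-up (partial reduction of a δ-lactone).

Step 12
Reactants: 14 lactol; 15 ethyl 2-(triphenyl-λ5-phosphanylidene)propanoate
Product: 16 ethyl (2E,6R,7R)-7-ethenyl-7-hydroxy-2,6-dimethylundec-2-en-9-ynoate
Conditions: toluene, 90 °C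
Reagents that add atoms: none
Why: The lactol opens to the hydroxy aldehyde, which the stabilised α-methyl ylide traps in a Wittig reaction that should give the E-trisubstituted enoate (C4'=C5') and releases the tertiary C4 hydroxyl.

Step 13
Reactants: 17 pent-3-yn-1-ol
Product: 19 (3E)-4-iodopent-3-en-1-ol, via alkenylzirconocene chloride 18 (not isolated)
Conditions: Cp2Zr(H)Cl (2.2 equiv), THF, rt; then I2, 0 °C
Reagents that add atoms: iodine, II
Why: Syn-hydrozirconation of the methyl-capped alkyne puts zirconium on the methyl-bearing carbon and iodinolysis proceeds with retention, which fixes the E geometry (hydrozirconation–iodination, well established for this alkynol).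

Step 14
Reactants: 17 pent-3-yn-1-ol
Product: 20 5-iodopent-2-yne
Conditions: PPh3, I2, imidazole, CH2Cl2, 0 °C → rt
Reagents that add atoms: iodine, II
Why: Appel-type iodination converts the primary alcohol into the iodide by SN2 displacement of the oxyphosphonium group.

Step 15
Reactants: 20 5-iodopent-2-yne; 19 (3E)-4-iodopent-3-en-1-ol
Product: 22 (3E)-4-methylnon-3-en-7-yn-1-ol, via pent-3-ynylzinc iodide 21 (not isolated)
Conditions: Zn, LiCl, THF, 40 °C; then 19, Pd(OAc)2, SPhos, THF, rt
Reagents that add atoms: none
Why: Zinc insertion into the primary iodide and Negishi sp3–sp2 coupling form C10–C11 with retention of the alkene geometry of 19, and this catalyst system is known to tolerate a free hydroxyl when the zinc reagent is used in excess.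

Step 16
Reactants: 22 (3E)-4-methylnon-3-en-7-yn-1-ol
Product: 24 (3E,7E)-8-iodo-4-methylnona-3,7-dien-1-ol, via alkenylzirconocene chloride 23 (not isolated)
Conditions: Cp2Zr(H)Cl (3 equiv), THF, 50 °C; then I2, 0 °C
Reagents that add atoms: iodine, II
Why: Hydrozirconation–iodination of the only alkyne, with excess reagent and gentle warming to equilibrate zirconium to the less hindered methyl terminus, should give the E-2-iodoalkene while the trisubstituted alkene stays untouched.

Step 17
Reactants: 24 iodo dienol
Product: 25 (2E,6E)-2,9-diiodo-6-methylnona-2,6-diene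
Conditions: PPh3, I2, imidazole, CH2Cl2, 0 °C
Reagents that add atoms: iodine, II
Why: Appel-type iodination of the primary homoallylic alcohol, which leaves both alkenes and the alkenyl iodide unchanged.

Step 18
Reactants: 25 diiodide; 26 prop-1-yn-1-yllithium
Product: 27 (2E,6E)-2-iodo-6-methyldodeca-2,6-dien-10-yne
Conditions: LiC≡CCH3, THF/DMPU, −20 °C → rt
Reagents that add atoms: none
Why: SN2 alkylation of the lithium acetylide at the primary alkyl iodide in a dipolar cosolvent installs the methyl-capped alkyne, while the alkenyl iodide does not react with an acetylide in the absence of a catalyst.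

Step 19
Reactants: 16 hydroxy enoate; 27 alkenyl iodide
Product: 29 ethyl (2E,6R,7S,10E,14E)-7-(but-2-yn-1-yl)-7-hydroxy-2,6,10,14-tetramethylicosa-2,10,14-trien-18-ynoate, via B-alkyl-9-BBN borane 28 (not isolated)
Conditions: 9-BBN, THF, rt; then aq Cs2CO3, 27, Pd(dppf)Cl2, AsPh3, DMF, rt
Reagents that add atoms: none
Why: 9-BBN hydroborates the monosubstituted alkene at its terminal carbon far faster than it attacks the internal alkyne or the enoate, and the B-alkyl Suzuki–Miyaura coupling joins C6 to C7 with retention of the E geometry of 27.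

Step 20
Reactants: 29 diyne
Product: 30 ethyl (2E,6R)-6-[(1S,7E,11E)-1-hydroxy-8,12-dimethylcyclotetradeca-7,11-dien-3-yn-1-yl]-2-methylhept-2-enoate
Conditions: [Mo(≡CC6H4-4-OMe)(OSiPh3)3] (10 mol %), MS 5 Å, toluene (2 mM), rt → 60 °C
Reagents that add atoms: none
Why: Ring-closing alkyne metathesis with a molybdenum alkylidyne silanolate catalyst joins the two methyl-capped alkynes into the C1≡C2 cycloalkyne while the sieves trap but-2-yne; alkenes, the ester and a hindered tertiary alcohol are tolerated and no stereocentre is touched.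

Step 21
Reactants: 30 cycloalkyne ester
Product: 31 (2E,6R)-6-[(1S,7E,11E)-1-hydroxy-8,12-dimethylcyclotetradeca-7,11-dien-3-yn-1-yl]-2-methylhept-2-en-1-ol
Conditions: i-Bu2AlH, CH2Cl2, −78 → 0 °C
Reagents that add atoms: none
Why: 1,2-Reduction of the enoate by the aluminium hydride gives the allylic alcohol (C6') and leaves the cycloalkyne and the alkenes unchanged.

Step 22
Reactants: 31 cycloalkyne diol
Product: 33 (2E,6R)-6-[(1S,3Z,7E,11E)-1-hydroxy-4,8,12-trimethylcyclotetradeca-3,7,11-trien-1-yl]-2-methylhept-2-en-1-ol, via alkenylmagnesium bromide 32 (not isolated)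
Conditions: MeMgBr (6 equiv), Fe(acac)3 (20 mol %), THF, 0 °C → rt; then aq NH4Cl
Reagents that add atoms: methylmagnesium bromide, C[Mg]Br
Why: Iron-catalysed, alkoxide-directed syn-carbomagnesiation of a homopropargylic alcohol places the metal on the proximal C2 and methyl on the distal C1 through a five-membered metallacycle that includes the C4 alkoxide, so protonation should give the Z-trisubstituted C1=C2 alkene.

**Compound list**

1 | (R)-pulegone, (5R)-5-methyl-2-(propan-2-ylidene)cyclohexan-1-one | C[C@@H]1CCC(=C(C)C)C(=O)C1 | starting material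
2 | (5R)-2-bromo-2-(2-bromopropan-2-yl)-5-methylcyclohexan-1-one (pulegone dibromide, C2 epimers) | C[C@@H]1CCC(Br)(C(C)(C)Br)C(=O)C1 | intermediate
3 | methyl (2R)-2-methyl-5-(propan-2-ylidene)cyclopentane-1-carboxylate (C1 epimers) | C[C@@H]1CCC(=C(C)C)C1C(=O)OC | intermediate
4 | methyl (2R)-2-methyl-5-oxocyclopentane-1-carboxylate (C1 epimerisable) | C[C@@H]1CCC(=O)C1C(=O)OC | intermediate
5 | 1-bromobut-2-yne | CC#CCBr | starting material
6 | methyl (1R,2R)-1-(but-2-yn-1-yl)-2-methyl-5-oxocyclopentane-1-carboxylate (butynyl trans to methyl) | O=C1[C@](CC#CC)(C(=O)OC)[C@H](C)CC1 | intermediate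
7 | (2S,3R)-2-(but-2-yn-1-yl)-2-(hydroxymethyl)-3-methylcyclopentan-1-ol (C1 epimers) | OC1[C@](CC#CC)(CO)[C@H](C)CC1 | intermediate
8 | (2S,3R)-2-(but-2-yn-1-yl)-2-{[tert-butyl(dimethyl)silyl]oxymethyl}-3-methylcyclopentan-1-ol (C1 epimers) | OC1[C@](CC#CC)(CO[Si](C)(C)C(C)(C)C)[C@H](C)CC1 | intermediate
9 | (2S,3R)-2-(but-2-yn-1-yl)-2-{[tert-butyl(dimethyl)silyl]oxymethyl}-3-methylcyclopentan-1-one | O=C1[C@](CC#CC)(CO[Si](C)(C)C(C)(C)C)[C@H](C)CC1 | intermediate
10 | (5R,6S)-6-(but-2-yn-1-yl)-6-{[tert-butyl(dimethyl)silyl]oxymethyl}-5-methyloxan-2-one | O=C1O[C@](CC#CC)(CO[Si](C)(C)C(C)(C)C)[C@H](C)CC1 | intermediate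
11 | (5R,6S)-6-(but-2-yn-1-yl)-6-(hydroxymethyl)-5-methyloxan-2-one | O=C1O[C@](CC#CC)(CO)[C@H](C)CC1 | intermediate
12 | (2S,3R)-2-(but-2-yn-1-yl)-3-methyl-6-oxooxane-2-carbaldehyde | O=C1O[C@](CC#CC)(C=O)[C@H](C)CC1 | intermediate
13 | (5R,6R)-6-(but-2-yn-1-yl)-6-ethenyl-5-methyloxan-2-one | O=C1O[C@](CC#CC)(C=C)[C@H](C)CC1 | intermediate
14 | (5R,6R)-6-(but-2-yn-1-yl)-6-ethenyl-5-methyloxan-2-ol (anomers) | OC1O[C@](CC#CC)(C=C)[C@H](C)CC1 | intermediate
15 | ethyl 2-(triphenyl-λ5-phosphanylidene)propanoate | CCOC(=O)C(C)=P(c1ccccc1)(c1ccccc1)c1ccccc1 | starting material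
16 | ethyl (2E,6R,7R)-7-ethenyl-7-hydroxy-2,6-dimethylundec-2-en-9-ynoate | CC#CC[C@](O)([C@H](C)CC/C=C(\C)C(=O)OCC)C=C | intermediate
17 | pent-3-yn-1-ol | CC#CCCO | starting material
18 | alkenylzirconocene chloride from 17: Cp2Zr(Cl) on C4 of the (3E)-pent-3-enyl chain, cis to the C3 hydrogen, oxygen as its Cp2Zr(Cl) alkoxide | C/C(=C\CCO[Zr](Cl)(C1C=CC=C1)C1C=CC=C1)[Zr](Cl)(C1C=CC=C1)C1C=CC=C1 | intermediate
19 | (3E)-4-iodopent-3-en-1-ol | I/C(C)=C/CCO | intermediate
20 | 5-iodopent-2-yne | CC#CCCI | intermediate
21 | pent-3-yn-1-ylzinc iodide | CC#CCC[Zn]I | intermediate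
22 | (3E)-4-methylnon-3-en-7-yn-1-ol | CC#CCC/C(C)=C/CCO | intermediate
23 | alkenylzirconocene chloride from 22: Cp2Zr(Cl) on C8 of the (3E,7E)-4-methylnona-3,7-dienyl chain, oxygen as its Cp2Zr(Cl) alkoxide | C/C(=C\CC/C(C)=C/CCO[Zr](Cl)(C1C=CC=C1)C1C=CC=C1)[Zr](Cl)(C1C=CC=C1)C1C=CC=C1 | intermediate
24 | (3E,7E)-8-iodo-4-methylnona-3,7-dien-1-ol | I/C(C)=C/CC/C(C)=C/CCO | intermediate
25 | (2E,6E)-2,9-diiodo-6-methylnona-2,6-diene | I/C(C)=C/CC/C(C)=C/CCI | intermediate
26 | prop-1-yn-1-yllithium | [Li]C#CC | starting material
27 | (2E,6E)-2-iodo-6-methyldodeca-2,6-dien-10-yne | I/C(C)=C/CC/C(C)=C/CCC#CC | intermediate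
28 | B-alkyl-9-borabicyclo[3.3.1]nonane from 16 (vinyl group turned into CH2CH2–B) | CC#CC[C@](O)([C@H](C)CC/C=C(\C)C(=O)OCC)CCB1C2CCCC1CCC2 | intermediate
29 | ethyl (2E,6R,7S,10E,14E)-7-(but-2-yn-1-yl)-7-hydroxy-2,6,10,14-tetramethylicosa-2,10,14-trien-18-ynoate | CC#CC[C@](O)([C@H](C)CC/C=C(\C)C(=O)OCC)CC/C(C)=C/CC/C(C)=C/CCC#CC | intermediate
30 | ethyl (2E,6R)-6-[(1S,7E,11E)-1-hydroxy-8,12-dimethylcyclotetradeca-7,11-dien-3-yn-1-yl]-2-methylhept-2-enoate | C1#CC[C@](O)([C@H](C)CC/C=C(\C)C(=O)OCC)CC/C(C)=C/CC/C(C)=C/CC1 | intermediate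
31 | (2E,6R)-6-[(1S,7E,11E)-1-hydroxy-8,12-dimethylcyclotetradeca-7,11-dien-3-yn-1-yl]-2-methylhept-2-en-1-ol | C1#CC[C@](O)([C@H](C)CC/C=C(\C)CO)CC/C(C)=C/CC/C(C)=C/CC1 | intermediate
32 | alkenylmagnesium bromide: 33 with MgBr on C2 in place of hydrogen (cis to the C1 methyl), both hydroxyls as bromomagnesium alkoxides | C/C1=C(\[Mg]Br)C[C@](O[Mg]Br)([C@H](C)CC/C=C(\C)CO[Mg]Br)CC/C(C)=C/CC/C(C)=C/CC1 | intermediate
33 | (2E,6R)-6-[(1S,3Z,7E,11E)-1-hydroxy-4,8,12-trimethylcyclotetradeca-3,7,11-trien-1-yl]-2-methylhept-2-en-1-ol (CNP0267300.1) | C/C1=C/C[C@](O)([C@H](C)CC/C=C(\C)CO)CC/C(C)=C/CC/C(C)=C/CC1 | target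

**Step count**

Total step count: 22 (steps 1–12 for the lactone-derived half, steps 13–18 for alkenyl iodide 27, steps 19–22 for union and endgame).
Longest linear sequence: 16 steps (1–12 and 19–22, from 1 to 33).

**Steps most likely to fail**

Step 22. The methyl transfer may stall or lose regiocontrol because the directing tertiary alkoxide lies inside the fourteen-membered ring, and iron hydride species formed on catalyst decay may reduce the alkyne instead. The fallback sets out from 31 and comes back at 33, and it builds the same alkene by hydrometalation and methyl cross-coupling in place of carbometalation. Excess Cp2Zr(H)Cl in THF at 50 °C should add H–Zr syn across C1≡C2 and settle zirconium on C1, the alkyne carbon remote from the quaternary C4, to give the cyclic alkenylzirconocene F1. Iodine then converts it with retention into the cyclic alkenyl iodide F2. Suzuki–Miyaura methylation of F2 with trimethylboroxine, Pd(dppf)Cl2 and K2CO3 in aqueous dioxane should place the methyl group on C1 with retention and give 33.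

Step 20. The free tertiary hydroxyl may exchange with the silanolate ligands and deactivate the alkylidyne, leaving open-chain diyne or oligomers. The fallback sets out from 29 and comes back at 30, and it masks the hydroxyl before ring closure. TMSOTf and 2,6-lutidine in CH2Cl2 at −78 °C should give the trimethylsilyl ether F3. The same alkyne metathesis on this aprotic substrate should give the silylated cycloalkyne F4. n-Bu4NF buffered with acetic acid in THF then removes the silyl group and returns 30.

Step 7. Addition of the peracid to a carbonyl group flanked by a quaternary carbon with a bulky silyloxymethyl group may be slow, so that long exposure erodes the silyl ether or lets migration of the ring CH2 compete. The fallback sets out from 9 and comes back at 11, and it exchanges the order of deprotection and oxygen insertion. HF·pyridine first frees the primary alcohol to give the hydroxymethyl ketone F5, whose smaller, hydrogen-bond-donating CH2OH group should ease peracid addition. Baeyer–Villiger oxidation of F5 with mCPBA and NaHCO3 then gives hydroxymethyl lactone 11 directly, with the same retentive migration of C4.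

**Further compounds**

F1 | step 22 | cyclic alkenylzirconocene chloride: 31 after syn H–Zr addition, Cp2Zr(Cl) on C1, both oxygens as Cp2Zr(Cl) alkoxides | Cl[Zr](C1C=CC=C1)(C1C=CC=C1)/C1=C/C[C@](O[Zr](Cl)(C2C=CC=C2)C2C=CC=C2)([C@H](C)CC/C=C(\C)CO[Zr](Cl)(C2C=CC=C2)C2C=CC=C2)CC/C(C)=C/CC/C(C)=C/CC1
F2 | step 22 | (2E,6R)-6-[(1S,3E,7E,11E)-1-hydroxy-4-iodo-8,12-dimethylcyclotetradeca-3,7,11-trien-1-yl]-2-methylhept-2-en-1-ol | I/C1=C/C[C@](O)([C@H](C)CC/C=C(\C)CO)CC/C(C)=C/CC/C(C)=C/CC1
F3 | step 20 | trimethylsilyl ether of 29 at the tertiary hydroxyl | CC#CC[C@](O[Si](C)(C)C)([C@H](C)CC/C=C(\C)C(=O)OCC)CC/C(C)=C/CC/C(C)=C/CCC#CC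
F4 | step 20 | trimethylsilyl ether of 30 at the tertiary hydroxyl | C1#CC[C@](O[Si](C)(C)C)([C@H](C)CC/C=C(\C)C(=O)OCC)CC/C(C)=C/CC/C(C)=C/CC1
F5 | step 7 | (2S,3R)-2-(but-2-yn-1-yl)-2-(hydroxymethyl)-3-methylcyclopentan-1-one | O=C1[C@](CC#CC)(CO)[C@H](C)CC1
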